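Read Thursday's run on the clock of a run already made, then check whether that clock asks for more J than the flask holds.

| flask | G | J | E | time |
|---|---|---|---|---|
| Monday's | 0.0800 M | 0.0960 M | 0.00400 M |  |
| Sunday's | 0.0400 M | 0.0560 M | 0.00400 M |  |
| Friday's | 0.120 M | 0.0960 M | 0.00400 M |  |
| Saturday's | 0.0800 M | 0.0960 M | 0.0120 M |  |
| Thursday's | 0.0800 M | 0.0480 M | 0.00800 M | 110 s |

| run | time / s | [L] / M |
|---|---|---|
| Monday's run | 4.4 | 8.3 × 10⁻⁴ |
| Monday's run | 7.5 | 0.00123 |
| Monday's run | 13 | 0.00290 |
| Monday's run | 22 | 0.00528 |
| Monday's run | 38 | 0.01038 |
| Monday's run | 64 | 0.02135 |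
| Monday's run | 110 | 0.04129 |
| Sunday's run | 4.4 | 3.0 × 10⁻⁴ |
| Sunday's run | 7.5 | 7.4 × 10⁻⁴ |
| Sunday's run | 13 | 0.00163 |
| Sunday's run | 22 | 0.00247 |
| Sunday's run | 38 | 0.00463 |
| Sunday's run | 64 | 0.00835 |
| Sunday's run | 110 | 0.01447 |
| Friday's run | 4.4 | 0.00104 |
| Friday's run | 7.5 | 0.00194 |
| Friday's run | 13 | 0.00421 |
| Friday's run | 22 | 0.00873 |
| Friday's run | 38 | 0.01781 |
| Friday's run | 64 | 0.03774 |
| Friday's run | 110 | 0.06635 |
| Saturday's run | 4.4 | 0.00196 |
| Saturday's run | 7.5 | 0.00385 |
| Saturday's run | 13 | 0.00798 |
| Saturday's run | 22 | 0.01412 |
| Saturday's run | 38 | 0.02640 |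
| Saturday's run | 64 | 0.04333 |
| Saturday's run | 110 | 0.06178 |

(standard deviation of a reading: 2 × 10⁻⁴ M)

- Overall: G + J -> L, with E as catalyst.
- Constant volume, constant temperature.
- A reading of a species includes what of it is bound.
- An order is taken over about fifteen percent of the charge, up and down.

- apparent order in [G] of the starting rate, round the charge of the Monday's run (the rate where two percent of its G have turned into L) (one fixed amount of L, the same in the runs compared)
- apparent order in [E] of the starting rate, round the charge of the Monday's run (the rate where two percent of its G have turned into L)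
- the Sunday's run starts with 0.0400 M less of G and of J than the Monday's run, and with no L. Compared where both hold the same amount of G, once fifteen percent of what the Sunday's run was charged with has turned into L, is the Sunday's run faster, slower or alike (within a tenth)?
- L in the Thursday's run at 110 s, as a share of the G charged

Monday's run and Saturday's run differ in their charge of the catalyst E and in nothing else. The bench rule says that the time to reach a given amount of the product L scales inversely with [E]. I test it at the L that Saturday's run reads at 38 s, which is 0.02640 M. Monday's run reaches that L at about 75.6 s, by a straight line between its readings. The rule therefore needs an exponent, which I call the clock exponent m, the power of [E] by which the time to a fixed L shrinks at a fixed charge of G and J: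

m = ln(time in Monday's run / time in Saturday's run) / ln(E in Saturday's run / E in Monday's run) = 0.627

This is a reading, and it is smaller than the 1 of the bench rule.

Thursday's run has the G of Saturday's run, and its 0.00800 M of E turns 110 s into this time on Saturday's clock:

85.3 s

Saturday's run, read between its last two points, holds 0.0519 M of L there. Here the rule meets its border. J is the limiting reagent of Thursday's run, since its 0.0480 M is less than its 0.0800 M of G, and the ratio of the first answer to that charge is 1.08. So the clock asks for more L than the J of Thursday's run can give, and the ceiling is 60.0% of the G.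

I put the first answer back in, this time letting the rate fall in proportion to the J remaining:

L = J₀ (1 − exp(−L₁/J₀)) = 0.0317 M

That is 39.6% of the G, and I judge it too low. The G of Sunday's run is 0.500 of the G of Monday's run. Between its first and third readings, Sunday's run gains 0.643 of what Monday's run gains, more than that G ratio, although it has 0.0560 M of J against 0.0960 M. These readings do not show the rate of Sunday's run following J in proportion. I commit to the middle of ceiling and second pass, 0.0399 M, or 49.9% of the G.

The forecast gave orders of 1.1 in G and 0.7 in E, called Sunday's run slower and put Thursday's run at 49%, holding that “J barely matters until it runs low”.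

The flask gives orders of 0.93 and 0.84, Sunday's run slower, and Thursday's run at 46.8%.

    E + G ⇌ EG (3.070 L mol⁻¹ s⁻¹, 0.1570 s⁻¹)
    EG + J → L + E (5.560 L mol⁻¹ s⁻¹)
    G + J + L → 2 L (3.170 L² mol⁻² s⁻¹)
    E + J ⇌ EJ, settled at all times (25.60 L mol⁻¹)

In Thursday's run, the catalyst stood as E, EG and EJ while EG + J made L, and as L built up, G + J + L ran beside that path. By 110 s Thursday's run held 0.0375 M of L, which is 72.3% of the 0.0519 M read at 85.3 s on Saturday's clock, with 0.0105 M of J left, bound J counted. With m at 0.627, the 107 s that Monday's run takes to reach half of its G becomes 53.7 s for Saturday's run, which stands at 58.6 s.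

(All runs are calculated with constants of no real substance, and the scatter is random.)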